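## Retrosynthetic overview

- Target 7 comes from its tri-O-methyl ether 6 by cleavage of three aryl methyl ethers (last step).
- 6 comes from aryl iodide 2, alkyne 3 and aryl iodide 4 in one pot: a Sonogashira coupling makes the C3a–C3 bond, then an arylative 5-endo-dig oxypalladation closes furan ring B (O1–C2) and reductive elimination makes the bond from C3 to C1' of ring C.
- Enabling feature: in benzo ring A, C3a sits between the two oxygen-bearing carbons C4 and C7a and para to C6 (CHO). Ring A therefore maps onto mirror-symmetric 3,5-dihydroxy-4-iodobenzaldehyde 2, whose two hydroxyls are equivalent: one closes ring B, the other remains as the C4–OH, so neither a protecting group nor regiocontrol is needed.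
- 2 comes from 1 by iodination between the two hydroxyls. Rings A, C and D are bought; ring B is the only ring formed (step 2).

Key step: step 2

Remark: the target has no stereogenic element, so no step needs stereocontrol; compounds 1, 3 and 4 are taken as commercial.

## Route

Step 1
Reactants: 1 3,5-dihydroxybenzaldehyde
Product: 2 3,5-dihydroxy-4-iodobenzaldehyde
Conditions: I2 (1.05 equiv), NaHCO3 (1.1 equiv), H2O/THF, 0 °C to rt
Reagents that add atoms: iodine, II
Why: Electrophilic aromatic iodination of the phenolate in aqueous bicarbonate should go to C4, the position flanked by both hydroxyls and para to the formyl group, by analogy with the conversion of resorcinol into 2-iodoresorcinol under the same conditions, and one equivalent of iodine at 0 °C limits multiple iodination.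

Step 2
Reactants: 2 3,5-dihydroxy-4-iodobenzaldehyde; 3 1-ethynyl-4-methoxybenzene; 4 1-iodo-3,5-dimethoxybenzene
Product: 6 3-(3,5-dimethoxyphenyl)-4-hydroxy-2-(4-methoxyphenyl)-1-benzofuran-6-carbaldehyde, via alkynylresorcinol 5 (not isolated)
Conditions: PdCl2(PPh3)2 (5 mol %), CuI (3 mol %), Et3N, THF, 25–40 °C (degassed); then 4 (1.5 equiv), MeCN, 90 °C
Reagents that add atoms: none
Why: A Sonogashira coupling (oxidative addition of zerovalent palladium into the C–I bond of 2, which the para formyl group activates, then transmetalation from the copper acetylide of 3 and reductive elimination) should first give alkynylresorcinol 5 at a temperature at which its free ortho hydroxyls do not yet add to the alkyne. After 4 is added and the mixture is heated, the same catalyst should insert into the C–I bond of 4, the arylpalladium iodide (divalent palladium) should bind the alkyne of 5, and one ortho phenoxide should attack the anisyl-bearing alkyne carbon anti to the metal, which closes the furan ring in the 5-endo-dig mode; reductive elimination from the benzofuran-3-yl(aryl)palladium species then forms the C3–aryl bond and regenerates zerovalent palladium. The closest known reaction type is the Cacchi arylative cyclisation of 2-alkynylphenols with aryl halides, including its one-pot three-component form from a 2-iodophenol, a terminal alkyne and an aryl iodide under Sonogashira conditions. No stereocentre is formed, and no regiochemical choice arises, because 5 has a mirror plane through C1, C4 and the alkyne axis, so that either hydroxyl closes the same furan and the other one becomes the C4 hydroxyl of 6. The selectivity that is needed is arylative cyclisation over plain hydroalkoxylation to the C3–H benzofuran; a mild first stage, a low CuI loading, an excess of 4 (its two meta methoxy groups are inductively withdrawing and do not slow oxidative addition) and MeCN at 90 °C in the second stage should secure it, and the tertiary amine base leaves the formyl group untouched. Adding 4 only after 2 is consumed keeps 4 out of the first coupling.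

Step 3
Reactants: 6 3-(3,5-dimethoxyphenyl)-4-hydroxy-2-(4-methoxyphenyl)-1-benzofuran-6-carbaldehyde
Product: 7 3-(3,5-dihydroxyphenyl)-4-hydroxy-2-(4-hydroxyphenyl)-1-benzofuran-6-carbaldehyde
Conditions: BBr3 (8 equiv), CH2Cl2 (dilute), −78 °C to rt; then ice/H2O
Reagents that add atoms: none
Why: BBr3-mediated aryl methyl ether cleavage (Lewis acid–base adduct, then bromide attack at the methyl carbon) should remove all three methyl groups, while the aryl aldehyde is only complexed reversibly and is returned on aqueous work-up; low temperature and dilution should hold back condensation of the formyl group with the electron-rich ring C.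

## Compound list

1 | 3,5-dihydroxybenzaldehyde | O=Cc1cc(O)cc(O)c1 | starting material
2 | 3,5-dihydroxy-4-iodobenzaldehyde | O=Cc1cc(O)c(I)c(O)c1 | intermediate
3 | 1-ethynyl-4-methoxybenzene (4-ethynylanisole) | C#Cc1ccc(OC)cc1 | starting material
4 | 1-iodo-3,5-dimethoxybenzene | COc1cc(I)cc(OC)c1 | starting material
5 | 3,5-dihydroxy-4-[(4-methoxyphenyl)ethynyl]benzaldehyde | O=Cc1cc(O)c(C#Cc2ccc(OC)cc2)c(O)c1 | intermediate (not isolated)
6 | 3-(3,5-dimethoxyphenyl)-4-hydroxy-2-(4-methoxyphenyl)-1-benzofuran-6-carbaldehyde | O=Cc1cc(O)c2c(-c3cc(OC)cc(OC)c3)c(-c3ccc(OC)cc3)oc2c1 | intermediate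
7 | 3-(3,5-dihydroxyphenyl)-4-hydroxy-2-(4-hydroxyphenyl)-1-benzofuran-6-carbaldehyde | O=Cc1cc(O)c2c(-c3cc(O)cc(O)c3)c(-c3ccc(O)cc3)oc2c1 | target

## Step count and risks

Total step count: 3. Longest linear sequence: 3 steps (1 → 2 → 6 → 7).

**Steps most likely to fail**

1. Step 2. The phenoxide of 5 may add across the alkyne (base- or copper-promoted) before the aryl group is transferred, which would leave C3 unsubstituted. Oxidative addition into the doubly ortho-oxygenated iodide 2 may also be slow. The fallback is a stepwise sequence of known reactions that sets out from 2 and comes back to the route at 7.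
   - Double O-methylation of 2 (MeI, K2CO3, DMF) should give 4-iodo-3,5-dimethoxybenzaldehyde F1.
   - Sonogashira coupling of F1 with 3 (PdCl2(PPh3)2, CuI, Et3N, 50 °C) should give 3,5-dimethoxy-4-[(4-methoxyphenyl)ethynyl]benzaldehyde F2, which cannot cyclise prematurely.
   - Electrophilic iodocyclisation (I2, CH2Cl2, rt) should give 3-iodo-4-methoxy-2-(4-methoxyphenyl)-1-benzofuran-6-carbaldehyde F3. A methoxy oxygen attacks the iodonium-activated alkyne anti to iodine and its methyl group is lost as iodomethane.
   - Suzuki–Miyaura coupling of F3 with (3,5-dimethoxyphenyl)boronic acid (Pd(PPh3)4, K2CO3, dioxane/H2O, 90 °C) should form the C3–aryl bond and give 3-(3,5-dimethoxyphenyl)-4-methoxy-2-(4-methoxyphenyl)-1-benzofuran-6-carbaldehyde F4.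
   - BBr3 under the conditions of step 3 should cleave the four methyl ethers of F4 to give 7.

2. Step 1. Iodination may occur at C2/C6 (ortho to the formyl group) or more than once, instead of only between the hydroxyls. The fallback fixes the position by directed metalation; it sets out from 1 and comes back at 2.
   - MOMCl and iPr2NEt in CH2Cl2 should give 3,5-bis(methoxymethoxy)benzaldehyde F5.
   - HC(OMe)3 in MeOH with catalytic pyridinium p-toluenesulfonate should give 1-(dimethoxymethyl)-3,5-bis(methoxymethoxy)benzene F6.
   - n-BuLi in THF at 0 °C should lithiate between the two cooperating MOM ethers; quenching with I2 at −78 °C should give 5-(dimethoxymethyl)-2-iodo-1,3-bis(methoxymethoxy)benzene F7.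
   - Aqueous HCl in MeOH at 50 °C should remove the acetal and both MOM groups and give 2.

3. Step 3. The Lewis-acid-activated formyl group may be attacked by the electron-rich ring C of a second molecule (hydroxyalkylation leading to oligomers), or ether cleavage may stop short. The fallback masks the carbonyl group during demethylation; it sets out from 6 and comes back at 7.
   - Propane-1,3-dithiol with catalytic BF3·OEt2 in CH2Cl2 at 0 °C should give 3-(3,5-dimethoxyphenyl)-6-(1,3-dithian-2-yl)-2-(4-methoxyphenyl)-1-benzofuran-4-ol F8.
   - BBr3 in CH2Cl2 (−78 °C to rt) should give 5-[6-(1,3-dithian-2-yl)-4-hydroxy-2-(4-hydroxyphenyl)-1-benzofuran-3-yl]benzene-1,3-diol F9, since the dithiane is inert to the reagent and not electrophilic.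
   - Alkylative hydrolysis of F9 (MeI, CaCO3, MeCN/H2O, 40 °C) should release the aldehyde and give 7.

Further compounds
F1 | step 2 | 4-iodo-3,5-dimethoxybenzaldehyde | COc1cc(C=O)cc(OC)c1I
F2 | step 2 | 3,5-dimethoxy-4-[(4-methoxyphenyl)ethynyl]benzaldehyde | COc1ccc(cc1)C#Cc1c(OC)cc(C=O)cc1OC
F3 | step 2 | 3-iodo-4-methoxy-2-(4-methoxyphenyl)-1-benzofuran-6-carbaldehyde | COc1ccc(cc1)-c1oc2cc(C=O)cc(OC)c2c1I
F4 | step 2 | 3-(3,5-dimethoxyphenyl)-4-methoxy-2-(4-methoxyphenyl)-1-benzofuran-6-carbaldehyde | COc1ccc(cc1)-c1oc2cc(C=O)cc(OC)c2c1-c1cc(OC)cc(OC)c1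
F5 | step 1 | 3,5-bis(methoxymethoxy)benzaldehyde | COCOc1cc(C=O)cc(OCOC)c1
F6 | step 1 | 1-(dimethoxymethyl)-3,5-bis(methoxymethoxy)benzene | COCOc1cc(cc(OCOC)c1)C(OC)OC
F7 | step 1 | 5-(dimethoxymethyl)-2-iodo-1,3-bis(methoxymethoxy)benzene | COCOc1cc(cc(OCOC)c1I)C(OC)OC
F8 | step 3 | 3-(3,5-dimethoxyphenyl)-6-(1,3-dithian-2-yl)-2-(4-methoxyphenyl)-1-benzofuran-4-ol | COc1ccc(cc1)-c1oc2cc(cc(O)c2c1-c1cc(OC)cc(OC)c1)C1SCCCS1
F9 | step 3 | 5-[6-(1,3-dithian-2-yl)-4-hydroxy-2-(4-hydroxyphenyl)-1-benzofuran-3-yl]benzene-1,3-diol | Oc1ccc(cc1)-c1oc2cc(cc(O)c2c1-c1cc(O)cc(O)c1)C1SCCCS1
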